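4 questions are asked of this flask, and we answer them through one height: how much left-handed product stands soon after the feed ends.

| setting | Friday's | Wednesday's | flask |
|---|---|---|---|
| left-handed substrate | 0.26 M | 0.26 M | 0.26 M |
| right-handed substrate | 0.26 M | 0.26 M | 0.26 M |
| coupling partner | 0.36 M (fed, over 3.0 min) | 0.57 M (fed, over 3.0 min) | 0.260 M (fed, over 3.0 min) |
| remark | run made earlier; the fed solution adds 1.0 times the starting volume | run made earlier; the fed solution adds 1.0 times the starting volume | the fed solution adds 1.0 times the starting volume |
| time |  |  | 1.5 h |

| run | time / min | left-handed product / % |
|---|---|---|
| Friday's | 1.33 | 14.9 |
| Friday's | 4.00 | 33.5 |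
| Friday's | 12.0 | 30.4 |
| Friday's | 30.0 | 29.8 |
| Friday's | 90.0 | 33.7 |
| Wednesday's | 1.33 | 22.7 |
| Wednesday's | 4.00 | 38.8 |
| Wednesday's | 12.0 | 32.2 |
| Wednesday's | 30.0 | 35.3 |
| Wednesday's | 90.0 | 44.4 |

(scatter of a reading: 0.5 percentage points)

* time, not beyond 1.5 h, at which the flask holds most left-handed product
* the amount of left-handed product, in percent of the left-handed substrate and right-handed substrate together charged, at that time
* earliest time at which at least nineteen twentieths of that best amount are there
* latest time at which they still are

- coupling partner is single-handed; left-handed substrate and right-handed substrate are mirror images of each other, charged as a racemate, each of them at the stated concentration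
- amounts are per litre of the starting volume; all of the dose is in the solution fed
- the numbers in the tables scatter with a standard deviation of 0.5 percentage points
- reactions considered so far: coupling partner + right-handed substrate -> right-handed product; coupling partner <-> dormant form; coupling partner + left-handed substrate -> left-handed product; left-handed product <-> right-handed product
- the handed part of coupling partner does not stay in what it makes, so the products of the two hands are mirror images too

We let each portion of coupling partner split between left-handed substrate and its rivals, right-handed substrate and the dormant form, with the share to left-handed product equal to c(left-handed substrate) / (c(left-handed substrate) + the even-split level), the even-split level being the c(left-handed substrate) at which a portion splits equally. We read it at 4.00 min. In Friday's run, 0.174 M of left-handed product from 0.36 M fed is a share of 48.4%, with 0.0858 M of left-handed substrate counted as left, so the level is 0.0915 M. In Wednesday's run the same steps give a share of 35.4% and a level of 0.106 M, so we carry the mean, 0.0989 M.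

For the flask we guess a share of 0.5, which leaves 0.130 M and returns 56.8%, higher than the guess. That guess is the weak link, so we go round once more: 56.8% leaves 0.112 M and returns 53.2%. The rounds swing, so we take their mean, 55.0%, which makes 27.5% of the charge. That is above 25.0%, half the dose as a share of the charge, so we expect the best early.

The forecast gives 25.3% at 0.06 h, lower than our height, calling it “marginally above the late value”; it has the near-best level first reached at 0.05 h, lost in a dip, regained later and last standing at 1.5 h.

The flask gives 28.8% at 0.0930 h, and the near-best level asked for stands from 0.0614 h to 0.165 h.

    coupling partner + right-handed substrate → right-handed product (k = 0.00600 M⁻¹ s⁻¹)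
    coupling partner ⇌ dormant form (K = 0.780, k = 0.0110 s⁻¹)
    coupling partner + left-handed substrate → left-handed product (k = 0.180 M⁻¹ s⁻¹)
    left-handed product ⇌ right-handed product (k = 0.00170 s⁻¹)

Our 27.5% lay 1.3 percentage points below that best. With 0.10 M of coupling partner, the neighbouring flask takes the same level and the same opening guess, and its rounds return 68.0% and 66.0%. Their mean makes 12.9% of the charge, and that neighbour's best is 12.8%.

All runs were generated by integration from invented constants.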